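**Retrosynthetic overview**

1. Diaporindene G (22) ⇐ 20 by fluoride and mild-acid removal of a silyl ether and of a threo-hydrobenzoin acetal, which protects the aldehyde and serves as the chiral controller.
2. 20 ⇐ indenyl aryl ether 18 by the key step: a thermal aromatic Claisen rearrangement makes the aryl–C bond to the indane methine and the exocyclic isopropylidene, and releases a phenoxide next to an (R)-oxirane; that phenoxide closes the 1,4-dioxane ring in the same flask by O–C bond formation with inversion.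
3. Enabling feature: in the target, the dioxane oxygen on the arene, the neighbouring aryl carbon that carries the indane, the indane methine and the exocyclic C=CMe2 form the array O–C(aryl)=C(aryl)–CH–C=CMe2, which is the product pattern of a [3,3] shift of an aryl 1,1-dimethylallyl ether. The other ortho position (second dioxane oxygen) and the para position (methyl) are blocked. The same oxygen is 1,2 to the oxygen bearing the three-carbon chain, so a 6-exo opening of an epoxidised prenyl ether can follow.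
4. 18 ⇐ ring-closing metathesis of 17 ⇐ methylenation of 16 ⇐ palladium-catalysed α-arylation of methyl ketone 8 (from 2-hydroxy-5-methylbenzaldehyde: tertiary O-alkylation, Dakin oxidation, prenylation, Shi epoxidation) with aryl bromide 15 (from 2-bromo-6-hydroxybenzaldehyde: acetalisation, vinylation, para-bromination, silylation).
5. Order of ring formation: dioxolane of the auxiliary (step 5), oxirane (step 4, other fragment), five-membered ring of the indene (step 11), 1,4-dioxane (step 12); both benzene rings come from the starting materials.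

Key step: step 12

Assumption: facial shielding by the acetal in step 12 rests on a conformational model (acetal C–H syn to the silyloxy oxygen, dioxolane leaning over the neighbouring vinylic carbon). Both enantiomers of the diol are commercial, and the one that gives the R indane methine is meant.

**Route**

Step 1
Reactants: 1 2-hydroxy-5-methylbenzaldehyde; 2 3-bromo-3-methylbutan-2-one
Product: 3 5-methyl-2-[(2-methyl-3-oxobutan-2-yl)oxy]benzaldehyde
Conditions: K2CO3, DMF, 50 °C
Reagents that add atoms: none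
Why: Williamson-type SN2 O-alkylation of the phenoxide at the carbonyl-activated tertiary bromide (the reaction type used for aryloxyisobutyryl compounds) should install the tertiary aryl ether whose oxygen later becomes the dioxane oxygen, and no stereocentre is formed.

Step 2
Reactants: 3 5-methyl-2-[(2-methyl-3-oxobutan-2-yl)oxy]benzaldehyde
Product: 5 3-(2-hydroxy-4-methylphenoxy)-3-methylbutan-2-one, via aryl formate 4 (not isolated)
Conditions: mCPBA, CH2Cl2, 0 °C to rt; aq. NaHCO3 wash; then K2CO3 (cat.), MeOH, rt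
Reagents that add atoms: mCPBA (3-chloroperoxybenzoic acid), OOC(=O)c1cccc(Cl)c1
Why: Dakin-type Baeyer–Villiger oxidation in which the electron-rich aryl group of the aldehyde migrates to give formate 4, which is methanolysed to the phenol, while the far less reactive ketone should survive at this temperature, and no stereocentre is formed.

Step 3
Reactants: 5 3-(2-hydroxy-4-methylphenoxy)-3-methylbutan-2-one; 6 1-bromo-3-methylbut-2-ene
Product: 7 3-methyl-3-{4-methyl-2-[(3-methylbut-2-en-1-yl)oxy]phenoxy}butan-2-one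
Conditions: K2CO3, DMF, rt
Reagents that add atoms: none
Why: Williamson etherification of the phenoxide of 5 (to which any ring-closed hemiketal form reverts under base) with the primary allylic bromide, no stereocentre being formed.

Step 4
Reactants: 7 3-methyl-3-{4-methyl-2-[(3-methylbut-2-en-1-yl)oxy]phenoxy}butan-2-one
Product: 8 3-(2-{[(2R)-3,3-dimethyloxiran-2-yl]methoxy}-4-methylphenoxy)-3-methylbutan-2-one
Conditions: D-fructose-derived Shi ketone (30 mol%), KHSO5 (as 2KHSO5·KHSO4·K2SO4), K2CO3, Bu4NHSO4 (cat.), MeCN/CH2(OMe)2/aqueous Na2B4O7 buffer, 0 °C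
Reagents that add atoms: potassium peroxymonosulfate (KHSO5), [K+].OOS([O-])(=O)=O
Why: Shi asymmetric epoxidation, in which the chiral dioxirane formed from the ketone catalyst should epoxidise the only alkene, a trisubstituted one, through the spiro transition state on the face that gives the (R)-oxirane (catalyst control).

Step 5
Reactants: 9 2-bromo-6-hydroxybenzaldehyde; 10 threo-1,2-diphenylethane-1,2-diol (one antipode)
Product: 11 3-bromo-2-(trans-4,5-diphenyl-1,3-dioxolan-2-yl)phenol
Conditions: TsOH·H2O (5 mol%), toluene, reflux, Dean–Stark trap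
Reagents that add atoms: none
Why: Acid-catalysed acetalisation with azeotropic removal of water, which protects the aldehyde and installs the C2-symmetric auxiliary without creating a stereocentre at the acetal carbon.

Step 6
Reactants: 11 3-bromo-2-(trans-4,5-diphenyl-1,3-dioxolan-2-yl)phenol; 12 potassium ethenyltrifluoroborate
Product: 13 3-ethenyl-2-(trans-4,5-diphenyl-1,3-dioxolan-2-yl)phenol
Conditions: PdCl2(dppf) (5 mol%), Cs2CO3, THF/H2O (9:1), 80 °C
Reagents that add atoms: none
Why: Suzuki–Miyaura cross-coupling of the aryl bromide with the vinyltrifluoroborate, which tolerates the free phenol and the acetal and forms no stereocentre.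

Step 7
Reactants: 13 3-ethenyl-2-(trans-4,5-diphenyl-1,3-dioxolan-2-yl)phenol
Product: 14 4-bromo-3-ethenyl-2-(trans-4,5-diphenyl-1,3-dioxolan-2-yl)phenol
Conditions: NBS, MeCN, −20 °C to 0 °C
Reagents that add atoms: N-bromosuccinimide (NBS), O=C1CCC(=O)N1Br
Why: Electrophilic aromatic bromination of a 2,3-disubstituted phenol in a polar solvent should go para to the free hydroxyl group and should be faster than any reaction of NBS at the vinyl group, no stereocentre being formed.

Step 8
Reactants: 14 4-bromo-3-ethenyl-2-(trans-4,5-diphenyl-1,3-dioxolan-2-yl)phenol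
Product: 15 [4-bromo-3-ethenyl-2-(trans-4,5-diphenyl-1,3-dioxolan-2-yl)phenoxy]tri(propan-2-yl)silane
Conditions: NaH, THF, 0 °C; then iPr3SiCl, rt
Reagents that add atoms: chlorotri(propan-2-yl)silane, CC(C)[Si](Cl)(C(C)C)C(C)C
Why: O-silylation of the sodium phenoxide gives a base-stable, fluoride-labile ether whose oxygen also fixes the acetal conformation used in step 12, and no stereocentre is formed.

Step 9
Reactants: 8 3-(2-{[(2R)-3,3-dimethyloxiran-2-yl]methoxy}-4-methylphenoxy)-3-methylbutan-2-one; 15 [4-bromo-3-ethenyl-2-(trans-4,5-diphenyl-1,3-dioxolan-2-yl)phenoxy]tri(propan-2-yl)silane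
Product: 16 3-(2-{[(2R)-3,3-dimethyloxiran-2-yl]methoxy}-4-methylphenoxy)-1-{3-(trans-4,5-diphenyl-1,3-dioxolan-2-yl)-2-ethenyl-4-{[tri(propan-2-yl)silyl]oxy}phenyl}-3-methylbutan-2-one
Conditions: Pd2(dba)3 (2.5 mol%), Xantphos (6 mol%), K3PO4, toluene, 80 °C
Reagents that add atoms: none
Why: Palladium-catalysed α-arylation of a ketone enolate, in which 8 can enolise only towards its methyl group so that mono-arylation there should give the benzyl ketone, the mild phosphate base sparing the oxirane and no stereocentre being formed or touched.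

Step 10
Reactants: 16 (the benzyl ketone of step 9)
Product: 17 (2R)-2-{[2-({3-[(3-(trans-4,5-diphenyl-1,3-dioxolan-2-yl)-2-ethenyl-4-{[tri(propan-2-yl)silyl]oxy}phenyl)methyl]-2-methylbut-3-en-2-yl}oxy)-5-methylphenoxy]methyl}-3,3-dimethyloxirane
Conditions: Cp2Ti(μ-CH2)(μ-Cl)AlMe2 (Tebbe reagent), pyridine, THF/toluene, −40 °C to 0 °C
Reagents that add atoms: Tebbe reagent Cp2Ti(μ-CH2)(μ-Cl)AlMe2, C[Al-]1(C)C[Ti](C2C=CC=C2)(C2C=CC=C2)[Cl+]1
Why: Tebbe methylenation, in which the titanium methylidene olefinates hindered and enolisable ketones through an oxatitanacyclobutane at low temperature, well below the temperature at which the new allyl aryl ether would rearrange, and no stereocentre is formed.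

Step 11
Reactants: 17 (the diene of step 10)
Product: 18 (2R)-2-{[2-({2-[4-(trans-4,5-diphenyl-1,3-dioxolan-2-yl)-5-{[tri(propan-2-yl)silyl]oxy}-1H-inden-2-yl]propan-2-yl}oxy)-5-methylphenoxy]methyl}-3,3-dimethyloxirane
Conditions: second-generation Grubbs catalyst (H2IMes)(PCy3)Cl2Ru=CHPh (5 mol%), CH2Cl2 (0.005 M), 40 °C; filtration through neutral alumina
Reagents that add atoms: none
Why: Ring-closing olefin metathesis between the styrene and the 1,1-disubstituted alkene should close the five-membered ring of a 2-substituted indene with loss of ethene and places the double bond unambiguously on the carbon next to the acetal-bearing ring position, the neutral conditions at 40 °C avoiding double-bond migration and premature rearrangement.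

Step 12
Reactants: 18 (the indenyl aryl ether of step 11)
Product: 20 2-[(2S)-8-[(1R)-7-(trans-4,5-diphenyl-1,3-dioxolan-2-yl)-2-(propan-2-ylidene)-6-{[tri(propan-2-yl)silyl]oxy}-2,3-dihydro-1H-inden-1-yl]-6-methyl-2,3-dihydro-1,4-benzodioxin-2-yl]propan-2-ol, via Claisen phenol 19 (not isolated)
Conditions: toluene (degassed), 120 °C, sealed tube, until 18 is consumed; then K2CO3 and DMF added to the same flask, 60 °C
Reagents that add atoms: none
Why: Proposed new method: heating should trigger a concerted, suprafacial [3,3] shift of the aryl 1,1-dimethylallyl ether in which the only free ortho carbon of the aryloxy ring bonds to the vinylic CH of the indene, the alkene moves to the exocyclic C=CMe2 position and the ortho-dienone tautomerises to phenol 19, whose oxygen now sits next to the epoxy ether; added K2CO3 then lets the phenoxide open the oxirane at its CH carbon. The closest known reaction types are the thermal aromatic Claisen rearrangement of aryl 1,1-dimethylallyl (reverse-prenyl) ethers and the base-mediated cyclisation of 2-(oxiranylmethoxy)phenols to 2-substituted 1,4-benzodioxanes; new are their telescoping and the relay of chirality from a peri acetal. The only ring closed is the 1,4-dioxane, by 6-exo-tet attack of the phenoxide, anionic conditions disfavouring the 7-endo attack at the tertiary carbon. The indane methine is set in the [3,3] step by the trans-diphenyldioxolane, as the enantiomer whose phenyl group should cover one face (Re) of the vinylic carbon when the acetal C–H lies syn to the silyloxy oxygen, so that bonding on the open face gives R; the dioxane carbon is set by SN2 inversion of the (R)-oxirane and becomes S. Regioselectivity is secured by the substrate, since the second ortho position carries the ether oxygen and the para position the methyl group, and the neutral, non-polar first stage avoids both base-induced migration of the indene double bond (which would deliver the aryl group to the other benzylic carbon) and ionisation of the tertiary ether.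

Step 13
Reactants: 20 (the silyl- and acetal-protected benzodioxane of step 12)
Product: 22 (3R)-5-hydroxy-3-[(3S)-3-(2-hydroxypropan-2-yl)-7-methyl-2,3-dihydro-1,4-benzodioxin-5-yl]-2-(propan-2-ylidene)-2,3-dihydro-1H-indene-4-carbaldehyde (Diaporindene G), via desilylated acetal 21 (not isolated)
Conditions: Bu4NF, AcOH, THF, 0 °C; then AcOH/H2O (4:1), 40 °C
Reagents that add atoms: water, O
Why: Buffered fluoride desilylation frees the phenol, whose ortho position should make the benzylic acetal labile enough for hydrolysis in aqueous acetic acid, conditions too mild to protonate the tetrasubstituted alkene, ionise the tertiary alcohol or disturb either stereocentre.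

**Compound list**

1 | 2-hydroxy-5-methylbenzaldehyde | Cc1ccc(O)c(C=O)c1 | starting material
2 | 3-bromo-3-methylbutan-2-one | CC(=O)C(C)(C)Br | starting material
3 | 5-methyl-2-[(2-methyl-3-oxobutan-2-yl)oxy]benzaldehyde | Cc1ccc(OC(C)(C)C(C)=O)c(C=O)c1 | intermediate
4 | 5-methyl-2-[(2-methyl-3-oxobutan-2-yl)oxy]phenyl formate | Cc1ccc(OC(C)(C)C(C)=O)c(OC=O)c1 | intermediate (not isolated)
5 | 3-(2-hydroxy-4-methylphenoxy)-3-methylbutan-2-one | Cc1ccc(OC(C)(C)C(C)=O)c(O)c1 | intermediate
6 | 1-bromo-3-methylbut-2-ene (prenyl bromide) | CC(C)=CCBr | starting material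
7 | 3-methyl-3-{4-methyl-2-[(3-methylbut-2-en-1-yl)oxy]phenoxy}butan-2-one | Cc1ccc(OC(C)(C)C(C)=O)c(OCC=C(C)C)c1 | intermediate
8 | 3-(2-{[(2R)-3,3-dimethyloxiran-2-yl]methoxy}-4-methylphenoxy)-3-methylbutan-2-one | Cc1ccc(OC(C)(C)C(C)=O)c(OC[C@H]2OC2(C)C)c1 | intermediate
9 | 2-bromo-6-hydroxybenzaldehyde | O=Cc1c(O)cccc1Br | starting material
10 | threo-1,2-diphenylethane-1,2-diol (threo-hydrobenzoin; the structures do not show this auxiliary's hand) | OC(c1ccccc1)C(O)c1ccccc1 | starting material
11 | 3-bromo-2-(trans-4,5-diphenyl-1,3-dioxolan-2-yl)phenol | Oc1cccc(Br)c1C1OC(c2ccccc2)C(c2ccccc2)O1 | intermediate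
12 | potassium ethenyltrifluoroborate | C=C[B-](F)(F)F.[K+] | starting material
13 | 3-ethenyl-2-(trans-4,5-diphenyl-1,3-dioxolan-2-yl)phenol | Oc1cccc(C=C)c1C1OC(c2ccccc2)C(c2ccccc2)O1 | intermediate
14 | 4-bromo-3-ethenyl-2-(trans-4,5-diphenyl-1,3-dioxolan-2-yl)phenol | Oc1ccc(Br)c(C=C)c1C1OC(c2ccccc2)C(c2ccccc2)O1 | intermediate
15 | [4-bromo-3-ethenyl-2-(trans-4,5-diphenyl-1,3-dioxolan-2-yl)phenoxy]tri(propan-2-yl)silane | CC(C)[Si](Oc1ccc(Br)c(C=C)c1C1OC(c2ccccc2)C(c2ccccc2)O1)(C(C)C)C(C)C | intermediate
16 | 3-(2-{[(2R)-3,3-dimethyloxiran-2-yl]methoxy}-4-methylphenoxy)-1-{3-(trans-4,5-diphenyl-1,3-dioxolan-2-yl)-2-ethenyl-4-{[tri(propan-2-yl)silyl]oxy}phenyl}-3-methylbutan-2-one | Cc1ccc(OC(C)(C)C(=O)Cc2ccc(O[Si](C(C)C)(C(C)C)C(C)C)c(C3OC(c4ccccc4)C(c4ccccc4)O3)c2C=C)c(OC[C@H]2OC2(C)C)c1 | intermediate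
17 | (2R)-2-{[2-({3-[(3-(trans-4,5-diphenyl-1,3-dioxolan-2-yl)-2-ethenyl-4-{[tri(propan-2-yl)silyl]oxy}phenyl)methyl]-2-methylbut-3-en-2-yl}oxy)-5-methylphenoxy]methyl}-3,3-dimethyloxirane (methylidene analogue of 16) | Cc1ccc(OC(C)(C)C(=C)Cc2ccc(O[Si](C(C)C)(C(C)C)C(C)C)c(C3OC(c4ccccc4)C(c4ccccc4)O3)c2C=C)c(OC[C@H]2OC2(C)C)c1 | intermediate
18 | (2R)-2-{[2-({2-[4-(trans-4,5-diphenyl-1,3-dioxolan-2-yl)-5-{[tri(propan-2-yl)silyl]oxy}-1H-inden-2-yl]propan-2-yl}oxy)-5-methylphenoxy]methyl}-3,3-dimethyloxirane | Cc1ccc(OC(C)(C)C2=Cc3c(C2)ccc(O[Si](C(C)C)(C(C)C)C(C)C)c3C2OC(c3ccccc3)C(c3ccccc3)O2)c(OC[C@H]2OC2(C)C)c1 | intermediate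
19 | 2-[(1R)-7-(trans-4,5-diphenyl-1,3-dioxolan-2-yl)-2-(propan-2-ylidene)-6-{[tri(propan-2-yl)silyl]oxy}-2,3-dihydro-1H-inden-1-yl]-6-{[(2R)-3,3-dimethyloxiran-2-yl]methoxy}-4-methylphenol | CC(C)=C1Cc2ccc(O[Si](C(C)C)(C(C)C)C(C)C)c(C3OC(c4ccccc4)C(c4ccccc4)O3)c2[C@@H]1c1cc(C)cc(OC[C@H]2OC2(C)C)c1O | intermediate (not isolated)
20 | 2-[(2S)-8-[(1R)-7-(trans-4,5-diphenyl-1,3-dioxolan-2-yl)-2-(propan-2-ylidene)-6-{[tri(propan-2-yl)silyl]oxy}-2,3-dihydro-1H-inden-1-yl]-6-methyl-2,3-dihydro-1,4-benzodioxin-2-yl]propan-2-ol | CC(C)=C1Cc2ccc(O[Si](C(C)C)(C(C)C)C(C)C)c(C3OC(c4ccccc4)C(c4ccccc4)O3)c2[C@@H]1c1cc(C)cc2c1O[C@H](C(C)(C)O)CO2 | intermediate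
21 | (3R)-4-(trans-4,5-diphenyl-1,3-dioxolan-2-yl)-3-[(3S)-3-(2-hydroxypropan-2-yl)-7-methyl-2,3-dihydro-1,4-benzodioxin-5-yl]-2-(propan-2-ylidene)-2,3-dihydro-1H-inden-5-ol | CC(C)=C1Cc2ccc(O)c(C3OC(c4ccccc4)C(c4ccccc4)O3)c2[C@@H]1c1cc(C)cc2c1O[C@H](C(C)(C)O)CO2 | intermediate (not isolated)
22 | Diaporindene G, (3R)-5-hydroxy-3-[(3S)-3-(2-hydroxypropan-2-yl)-7-methyl-2,3-dihydro-1,4-benzodioxin-5-yl]-2-(propan-2-ylidene)-2,3-dihydro-1H-indene-4-carbaldehyde | CC(C)=C1Cc2ccc(O)c(C=O)c2[C@@H]1c1cc(C)cc2c1O[C@H](C(C)(C)O)CO2 | target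

**Step count and risks**

Total step count: 13. Longest linear sequence: 9 steps (steps 1–4 then 9–13; the branch through steps 5–8 is equally long).

Steps most likely to fail:

1. Step 12. The risk is insufficient facial discrimination in the [3,3] shift if the acetal is less conformationally locked than modelled, with heterolysis of the tertiary allylic C–O bond as a competing process. Fallback (known chemistry, stereocontrol replaced by separation): it sets out from 18 and returns at 20. The rearrangement would be run alone (toluene, 120 °C) and phenol 19 isolated together with its epimer at the indane methine, the (1S)-epimeric phenol F1. The mixture would then be cyclised in a separate operation (K2CO3, DMF, 60 °C), and 20 would be separated from the (1S)-epimeric benzodioxane F2 by chromatography or crystallisation. This is possible because the acetal and the dioxane carbon make the two epimers diastereomers.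

2. Step 11. The risk is slow ring closure onto the hindered 1,1-disubstituted alkene, so that thermal [3,3] rearrangement of the diene onto its own methylidene terminus or homodimerisation of the styrene competes. Fallback: it sets out from 16 (so it also bypasses step 10) and returns at 18. Lemieux–Johnson cleavage of the vinyl group (OsO4 cat., NaIO4, 2,6-lutidine, dioxane/H2O) would give the keto aldehyde F3. Chemoselective reduction (NaBH4, MeOH, −40 °C) would give the benzylic alcohol F4. Appel bromination (CBr4, PPh3, 2,6-lutidine, CH2Cl2, 0 °C) would give the benzylic bromide F5, and quaternisation (PPh3, MeCN, 50 °C) the phosphonium bromide F6. Intramolecular Wittig olefination of the ketone (one equivalent of KOtBu, THF, −78 °C to 0 °C) would then close the indene with the double bond in the same defined position.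

3. Step 10. The risk is opening of the oxirane by the Lewis-acidic aluminium by-products, or enolisation of the benzyl ketone in place of methylenation. Fallback: it sets out from 8 (and uses 15) and returns at 17, bypassing 16 and any carbonyl methylenation. Ketone 8 would be converted into the enol triflate F7 (KN(SiMe3)2, PhNTf2, THF, −78 °C). F7 would be coupled with bis(pinacolatoboryl)methane (Pd[P(tBu)3]2 cat., aq. KOH, dioxane, rt) to give the 2-substituted allylboronate F8. F8 would then be joined to aryl bromide 15 by Suzuki–Miyaura allyl–aryl coupling (PdCl2(dppf), K3PO4, THF/H2O, 50 °C), where attack at either allyl terminus gives the same diene.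

**Further compounds**

F1 | step 12 | 2-[(1S)-7-(trans-4,5-diphenyl-1,3-dioxolan-2-yl)-2-(propan-2-ylidene)-6-{[tri(propan-2-yl)silyl]oxy}-2,3-dihydro-1H-inden-1-yl]-6-{[(2R)-3,3-dimethyloxiran-2-yl]methoxy}-4-methylphenol | CC(C)=C1Cc2ccc(O[Si](C(C)C)(C(C)C)C(C)C)c(C3OC(c4ccccc4)C(c4ccccc4)O3)c2[C@H]1c1cc(C)cc(OC[C@H]2OC2(C)C)c1O
F2 | step 12 | 2-[(2S)-8-[(1S)-7-(trans-4,5-diphenyl-1,3-dioxolan-2-yl)-2-(propan-2-ylidene)-6-{[tri(propan-2-yl)silyl]oxy}-2,3-dihydro-1H-inden-1-yl]-6-methyl-2,3-dihydro-1,4-benzodioxin-2-yl]propan-2-ol | CC(C)=C1Cc2ccc(O[Si](C(C)C)(C(C)C)C(C)C)c(C3OC(c4ccccc4)C(c4ccccc4)O3)c2[C@H]1c1cc(C)cc2c1O[C@H](C(C)(C)O)CO2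
F3 | step 11 | 2-[3-(2-{[(2R)-3,3-dimethyloxiran-2-yl]methoxy}-4-methylphenoxy)-3-methyl-2-oxobutyl]-6-(trans-4,5-diphenyl-1,3-dioxolan-2-yl)-5-{[tri(propan-2-yl)silyl]oxy}benzaldehyde | Cc1ccc(OC(C)(C)C(=O)Cc2ccc(O[Si](C(C)C)(C(C)C)C(C)C)c(C3OC(c4ccccc4)C(c4ccccc4)O3)c2C=O)c(OC[C@H]2OC2(C)C)c1
F4 | step 11 | 3-(2-{[(2R)-3,3-dimethyloxiran-2-yl]methoxy}-4-methylphenoxy)-1-{3-(trans-4,5-diphenyl-1,3-dioxolan-2-yl)-2-(hydroxymethyl)-4-{[tri(propan-2-yl)silyl]oxy}phenyl}-3-methylbutan-2-one | Cc1ccc(OC(C)(C)C(=O)Cc2ccc(O[Si](C(C)C)(C(C)C)C(C)C)c(C3OC(c4ccccc4)C(c4ccccc4)O3)c2CO)c(OC[C@H]2OC2(C)C)c1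
F5 | step 11 | 1-{2-(bromomethyl)-3-(trans-4,5-diphenyl-1,3-dioxolan-2-yl)-4-{[tri(propan-2-yl)silyl]oxy}phenyl}-3-(2-{[(2R)-3,3-dimethyloxiran-2-yl]methoxy}-4-methylphenoxy)-3-methylbutan-2-one | Cc1ccc(OC(C)(C)C(=O)Cc2ccc(O[Si](C(C)C)(C(C)C)C(C)C)c(C3OC(c4ccccc4)C(c4ccccc4)O3)c2CBr)c(OC[C@H]2OC2(C)C)c1
F6 | step 11 | ({2-[3-(2-{[(2R)-3,3-dimethyloxiran-2-yl]methoxy}-4-methylphenoxy)-3-methyl-2-oxobutyl]-6-(trans-4,5-diphenyl-1,3-dioxolan-2-yl)-5-{[tri(propan-2-yl)silyl]oxy}phenyl}methyl)triphenylphosphonium bromide | Cc1ccc(OC(C)(C)C(=O)Cc2ccc(O[Si](C(C)C)(C(C)C)C(C)C)c(C3OC(c4ccccc4)C(c4ccccc4)O3)c2C[P+](c3ccccc3)(c3ccccc3)c3ccccc3)c(OC[C@H]2OC2(C)C)c1.[Br-]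
F7 | step 10 | 3-(2-{[(2R)-3,3-dimethyloxiran-2-yl]methoxy}-4-methylphenoxy)-3-methylbut-1-en-2-yl trifluoromethanesulfonate | Cc1ccc(OC(C)(C)C(=C)OS(=O)(=O)C(F)(F)F)c(OC[C@H]2OC2(C)C)c1
F8 | step 10 | (2R)-3,3-dimethyl-2-{[5-methyl-2-({2-methyl-3-[(4,4,5,5-tetramethyl-1,3,2-dioxaborolan-2-yl)methyl]but-3-en-2-yl}oxy)phenoxy]methyl}oxirane | Cc1ccc(OC(C)(C)C(=C)CB2OC(C)(C)C(C)(C)O2)c(OC[C@H]2OC2(C)C)c1
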